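**Plan**

1. Ring numbering: C1 (CHOH), C2=C3, C4, C5 (tertiary carbinol carrying the chain C1′–C16′), C6. The retrosynthesis first cuts C1′–C2′, giving a spiro-epoxide at C5/C1′ and a C15 Z-alkenyl Grignard reagent, and then takes C1′ back to a carboxyl group.
2. With C1′ as CO2H, the array C1′(=O)–C5(OR)–C4–C3=C2 is a 2-alkoxy-4-enoic acid. A retro-[3,3] shift cuts C4–C5 and rejoins the carboxyl oxygen to C2, which leads to a 3-alkoxy-5-silyloxy-6-vinyl δ-lactone.
3. The lactone is cut at its ring C–O bond (oxidative lactonisation of a 1,5-diol) and between the two carbinol carbons (syn-alkoxyallylboration of an aldehyde whose future carboxyl carbon is masked as an anisylidene acetal).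
4. Forward order: acetal, aldehyde, syn-diol unit, δ-lactone, ring contraction to the cyclohexene (the only carbocycle), spiro-epoxide, chain coupling, desilylation.
5. Stereochemistry: the allylborane sets both carbinol centres (reagent control, syn). The silyloxy centre becomes C1. The vinyl carbinol centre is consumed in the suprafacial shift and fixes C5. The Z-alkene comes from a Lindlar semi-hydrogenation.

Key step: step 8

Abbreviations: TBS = tert-butyldimethylsilyl, PMB = 4-methoxybenzyl, MOM = methoxymethyl, Ipc = isopinocampheyl. Lactone positions: O1, C2 (C=O), C3 (OPMB), C4, C5 (OTBS), C6 (vinyl).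

Remark: pent-4-ene-1,2-diol is used as the racemate and its anisylidene acetal as a cis/trans mixture; both centres are erased later (acetal opening in step 5, enolisation in step 8), so they are drawn without descriptors up to compound 15.

Remark: the allylborane of the (−)-α-pinene series is assumed to add to the Re face of 4, as it does with unbranched aliphatic aldehydes; if the opposite sense were found, (−)-Ipc2BOMe would be used instead.

**Route**

Step 1
Reactants: 1 pent-4-ene-1,2-diol
Product: 2 2-(4-methoxyphenyl)-4-(prop-2-en-1-yl)-1,3-dioxolane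
Conditions: 4-MeOC6H4CH(OMe)2, pyridinium p-toluenesulfonate (cat.), CH2Cl2, rt
Reagents that add atoms: 4-methoxybenzaldehyde dimethyl acetal, COC(OC)c1ccc(OC)cc1
Why: Acid-catalysed transacetalisation closes the five-membered anisylidene acetal on the 1,2-diol; it masks the future carboxyl carbon at the alcohol level (so the γ-hydroxyl made in step 3 cannot lactonise) and already carries the aryl group of the later PMB ether, while the new acetal centre forms without control and is removed in step 5.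

Step 2
Reactants: 2 2-(4-methoxyphenyl)-4-(prop-2-en-1-yl)-1,3-dioxolane
Product: 4 [2-(4-methoxyphenyl)-1,3-dioxolan-4-yl]acetaldehyde, via vicinal diol 3 (not isolated)
Conditions: OsO4 (2 mol%), NaIO4, 2,6-lutidine, dioxane/H2O, rt
Reagents that add atoms: osmium tetroxide, O=[Os](=O)(=O)=O; sodium periodate, [Na+].[O-]I(=O)(=O)=O
Why: Lemieux–Johnson cleavage (OsO4 dihydroxylation, then periodate glycol scission) turns the terminal alkene into the aldehyde under lutidine-buffered conditions that should leave the acid-labile acetal and the electron-rich arene untouched.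

Step 3
Reactants: 4 [2-(4-methoxyphenyl)-1,3-dioxolan-4-yl]acetaldehyde; 5 allyl methoxymethyl ether
Product: 8 (2S,3S)-1-[2-(4-methoxyphenyl)-1,3-dioxolan-4-yl]-3-(methoxymethoxy)pent-4-en-2-ol, via allylborane 6 (not isolated), via borinate ester 7 (not isolated)
Conditions: 5, s-BuLi, THF, −78 °C; (+)-Ipc2BOMe [(+)-B-methoxydiisopinocampheylborane, from (−)-α-pinene]; BF3·OEt2; then 4, −78 °C; NaOH, H2O2, 0 °C → rt
Reagents that add atoms: none
Why: Brown (Z)-γ-alkoxyallylboration: metalation of 5 gives the Z-alkoxyallyl anion, which after borylation adds through a chair Zimmerman–Traxler transition state so that the Z-geometry becomes the syn relationship, while the Ipc groups steer the allyl unit to the Re face of 4 and set both new centres as 2S,3S; the free hydroxyl sits on the future silyloxy carbon and the MOM ether on the future lactone oxygen.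

Step 4
Reactants: 8 (2S,3S)-1-[2-(4-methoxyphenyl)-1,3-dioxolan-4-yl]-3-(methoxymethoxy)pent-4-en-2-ol
Product: 9 tert-butyl{[(2S,3S)-1-[2-(4-methoxyphenyl)-1,3-dioxolan-4-yl]-3-(methoxymethoxy)pent-4-en-2-yl]oxy}dimethylsilane
Conditions: TBSCl, imidazole, 4-(dimethylamino)pyridine (cat.), DMF, rt → 40 °C
Reagents that add atoms: tert-butyldimethylsilyl chloride, CC(C)(C)[Si](C)(C)Cl
Why: Standard silylation of the secondary alcohol with a silyl chloride and imidazole (a silyl triflate is avoided because it would open the anisylidene acetal); no stereocentre is touched.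

Step 5
Reactants: 9 tert-butyl{[(2S,3S)-1-[2-(4-methoxyphenyl)-1,3-dioxolan-4-yl]-3-(methoxymethoxy)pent-4-en-2-yl]oxy}dimethylsilane
Product: 10 (4S,5S)-4-(TBSO)-2-(PMBO)-5-(methoxymethoxy)hept-6-en-1-ol
Conditions: iBu2AlH (3 equiv), CH2Cl2, −78 → 0 °C; aq. KNaC4H4O6 work-up
Reagents that add atoms: none
Why: Reductive acetal opening: iBu2AlH coordinates the less hindered primary acetal oxygen, the C–O bond on that side breaks and hydride quenches the oxocarbenium ion, which should leave the PMB ether on the secondary oxygen and free the primary alcohol.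

Step 6
Reactants: 10 (4S,5S)-4-(TBSO)-2-(PMBO)-5-(methoxymethoxy)hept-6-en-1-ol
Product: 12 (4S,5S)-4-(TBSO)-2-(PMBO)hept-6-ene-1,5-diol, via bipyridinium salt 11 (not isolated)
Conditions: Me3SiOTf (3 equiv), 2,2′-bipyridyl (4.5 equiv), CH2Cl2, 0 °C → rt; then H2O, rt
Reagents that add atoms: none
Why: Silyl-triflate-mediated acetal cleavage: Me3SiOTf buffered by 2,2′-bipyridyl ionises only the acetal-type MOM ether to a pyridinium methyl ether that water hydrolyses, conditions under which the TBS and PMB ethers (no acetal carbon) should persist, while the primary alcohol is silylated transiently and freed again on work-up.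

Step 7
Reactants: 12 (4S,5S)-4-(TBSO)-2-(PMBO)hept-6-ene-1,5-diol
Product: 15 (5S,6S)-5-(TBSO)-6-ethenyl-3-(PMBO)oxan-2-one, via hydroxy aldehyde 13 (not isolated), via lactol 14 (not isolated)
Conditions: TEMPO (2,2,6,6-tetramethylpiperidin-1-oxyl, 0.2 equiv), PhI(OAc)2 (3 equiv), CH2Cl2, rt
Reagents that add atoms: none
Why: Oxoammonium oxidation of the primary alcohol, ring closure of the aldehyde onto the allylic hydroxyl and further oxidation of the lactol give the δ-lactone (oxidative lactonisation of a 1,5-diol); primary alcohols react far faster than secondary ones and the γ-oxygen is silylated, so only the six-membered lactone can form.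

Step 8
Reactants: 15 (5S,6S)-5-(TBSO)-6-ethenyl-3-(PMBO)oxan-2-one
Product: 18 (1S,5S)-5-(TBSO)-1-(PMBO)cyclohex-3-ene-1-carboxylic acid, via silyl ketene acetal 16 (not isolated), via trimethylsilyl ester 17 (not isolated)
Conditions: Me3SiCl/Et3N (premixed), THF, −78 °C; LiN(iPr)2, −78 °C → rt; then toluene, 100 °C; aq. citric acid work-up
Reagents that add atoms: none
Why: Deprotonation at C3 in the presence of Me3SiCl traps the lactone enolate as cyclic silyl ketene acetal 16, whose array C3=C2–O1–C6–CH=CH2 undergoes a concerted suprafacial [3,3]-sigmatropic shift (Ireland–Claisen rearrangement) that forms the C3–CH2 bond (C4–C5 of the target) and breaks O1–C6 to give silyl ester 17, hydrolysed on work-up. The closest known reaction type is the ring contraction of silyl ketene acetals of 6-alkenyl δ-lactones and 6-alkenyl-1,4-dioxan-2-ones to cyclohexene- and dihydropyran-carboxylic acids. The cyclohexene closes in a pericyclic mode through a boat-like transition state of bicyclo[2.2.2]octane shape (the lactone ring allows no chair), so the new ring alkene (C2=C3 of the target) is necessarily cis. The quaternary centre is controlled by the vinyl-bearing C6: the vinyl terminus can reach only its own face of the ketene acetal, and because vinyl and silyloxy groups are cis on the lactone, the PMB ether at the new quaternary carbon ends up cis to the silyloxy group (1S,5S), whereas the C3 configuration of 15 is irrelevant since C3 is planar in 16. The step needs O-silylation to outrun C-silylation or enolate decomposition, which the in situ quench at −78 °C should secure, and no β-elimination can compete because C4 carries no leaving group.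

Step 9
Reactants: 18 (1S,5S)-5-(TBSO)-1-(PMBO)cyclohex-3-ene-1-carboxylic acid
Product: 19 [(1S,5S)-5-(TBSO)-1-(PMBO)cyclohex-3-en-1-yl]methanol
Conditions: LiAlH4, THF, 0 °C → 40 °C
Reagents that add atoms: none
Why: Hydride reduction of the carboxylic acid (via its aluminium carboxylate) to the primary alcohol; silyl ether, PMB ether and the isolated alkene are inert to LiAlH4, and the quaternary centre is not involved.

Step 10
Reactants: 19 [(1S,5S)-5-(TBSO)-1-(PMBO)cyclohex-3-en-1-yl]methanol
Product: 20 [(1S,5S)-5-(TBSO)-1-(PMBO)cyclohex-3-en-1-yl]methyl methanesulfonate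
Conditions: MsCl, Et3N, CH2Cl2, 0 °C
Reagents that add atoms: methanesulfonyl chloride, CS(=O)(=O)Cl
Why: Sulfonylation of the primary alcohol; it is placed before PMB removal so that no free neighbouring hydroxyl can trap the benzylic cation as an anisylidene acetal in the next step.

Step 11
Reactants: 20 [(1S,5S)-5-(TBSO)-1-(PMBO)cyclohex-3-en-1-yl]methyl methanesulfonate
Product: 22 (3S,7S)-7-(TBSO)-1-oxaspiro[2.5]oct-5-ene, via hydroxy mesylate 21 (not isolated)
Conditions: DDQ (2,3-dichloro-5,6-dicyano-1,4-benzoquinone), CH2Cl2/pH 7 buffer, 0 °C → rt; aq. NaHCO3 wash; then K2CO3, MeOH, rt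
Reagents that add atoms: none
Why: Oxidative PMB cleavage by DDQ (hydride abstraction, hydrolysis of the oxocarbenium ion) frees the tertiary alcohol, whose alkoxide then displaces the mesylate in an intramolecular Williamson reaction (3-exo-tet) to the spiro-epoxide; the C–O bond at the quaternary carbon is never broken, so its configuration is retained.

Step 12
Reactants: 23 5-phenylpent-1-yne; 24 1,10-dibromodecane
Product: 26 (15-bromopentadec-4-yn-1-yl)benzene, via lithium acetylide 25 (not isolated)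
Conditions: 23, n-BuLi, THF, −78 °C; then 24 (4 equiv), DMPU, −78 °C → rt
Reagents that add atoms: none
Why: SN2 alkylation of a lithium acetylide by a primary bromide in a dipolar cosolvent; the excess of dibromide suppresses double alkylation and is recovered by distillation.

Step 13
Reactants: 26 (15-bromopentadec-4-yn-1-yl)benzene
Product: 27 [(4Z)-15-bromopentadec-4-en-1-yl]benzene
Conditions: H2 (1 atm), Pd/CaCO3 poisoned with Pb(OAc)2, quinoline, hexane/EtOAc, rt
Reagents that add atoms: none
Why: Lindlar semi-hydrogenation: syn delivery of hydrogen on the poisoned palladium surface gives the Z-alkene and stops at the alkene stage; the primary bromide should not be hydrogenolysed.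

Step 14
Reactants: 22 (3S,7S)-7-(TBSO)-1-oxaspiro[2.5]oct-5-ene; 27 [(4Z)-15-bromopentadec-4-en-1-yl]benzene
Product: 29 (1S,5S)-5-(TBSO)-1-[(12Z)-16-phenylhexadec-12-en-1-yl]cyclohex-3-en-1-ol, via Grignard reagent 28 (not isolated)
Conditions: 27, Mg, THF, rt → 40 °C; then CuI (10 mol%), 22, THF, −30 → 0 °C; H2O then aq. NH4Cl
Reagents that add atoms: none
Why: Copper-catalysed SN2 opening of the 2,2-disubstituted epoxide at its unhindered CH2 terminus by the alkyl Grignard reagent joins C1′ to C2′ and releases the tertiary alcohol with its configuration unchanged; low temperature and the copper catalyst should suppress halohydrin formation and epoxide rearrangement.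

Step 15
Reactants: 29 (1S,5S)-5-(TBSO)-1-[(12Z)-16-phenylhexadec-12-en-1-yl]cyclohex-3-en-1-ol
Product: 30 (1S,5S)-5-[(12Z)-16-phenylhexadec-12-en-1-yl]cyclohex-2-ene-1,5-diol
Conditions: Bu4NF, THF, 0 °C → rt
Reagents that add atoms: none
Why: Fluoride-induced desilylation of the allylic TBS ether; neither alkene nor the tertiary alcohol is affected, and the target is released.

**Compound list**

1 | pent-4-ene-1,2-diol (racemic) | OCC(O)CC=C | starting material
2 | 2-(4-methoxyphenyl)-4-(prop-2-en-1-yl)-1,3-dioxolane (racemic cis/trans mixture) | C=CCC1COC(c2ccc(OC)cc2)O1 | intermediate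
3 | 3-[2-(4-methoxyphenyl)-1,3-dioxolan-4-yl]propane-1,2-diol (not isolated) | OCC(O)CC1COC(c2ccc(OC)cc2)O1 | intermediate
4 | [2-(4-methoxyphenyl)-1,3-dioxolan-4-yl]acetaldehyde (racemic cis/trans mixture) | O=CCC1COC(c2ccc(OC)cc2)O1 | intermediate
5 | allyl methoxymethyl ether, 3-(methoxymethoxy)prop-1-ene | C=CCOCOC | starting material
6 | [(2Z)-3-(methoxymethoxy)prop-2-en-1-yl]di(isopinocampheyl)borane, Ipc groups of the (−)-α-pinene series (not isolated) | COCO/C=C\CB([C@H]1C[C@H]2C[C@@H]([C@@H]1C)C2(C)C)[C@H]1C[C@H]2C[C@@H]([C@@H]1C)C2(C)C | intermediate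
7 | (2S,3S)-1-[2-(4-methoxyphenyl)-1,3-dioxolan-4-yl]-3-(methoxymethoxy)pent-4-en-2-yl di(isopinocampheyl)borinate (not isolated) | O([C@@H](CC1COC(c2ccc(OC)cc2)O1)[C@H](C=C)OCOC)B([C@H]1C[C@H]2C[C@@H]([C@@H]1C)C2(C)C)[C@H]1C[C@H]2C[C@@H]([C@@H]1C)C2(C)C | intermediate
8 | (2S,3S)-1-[2-(4-methoxyphenyl)-1,3-dioxolan-4-yl]-3-(methoxymethoxy)pent-4-en-2-ol (mixture at the two dioxolane centres) | O[C@@H](CC1COC(c2ccc(OC)cc2)O1)[C@H](C=C)OCOC | intermediate
9 | tert-butyl{[(2S,3S)-1-[2-(4-methoxyphenyl)-1,3-dioxolan-4-yl]-3-(methoxymethoxy)pent-4-en-2-yl]oxy}dimethylsilane | CC(C)(C)[Si](C)(C)O[C@@H](CC1COC(c2ccc(OC)cc2)O1)[C@H](C=C)OCOC | intermediate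
10 | (4S,5S)-4-[(tert-butyldimethylsilyl)oxy]-2-[(4-methoxybenzyl)oxy]-5-(methoxymethoxy)hept-6-en-1-ol (C2 epimers) | CC(C)(C)[Si](C)(C)O[C@@H](CC(OCc1ccc(OC)cc1)CO)[C@H](C=C)OCOC | intermediate
11 | 1-({[(3S,4S)-4-[(tert-butyldimethylsilyl)oxy]-6-[(4-methoxybenzyl)oxy]-7-[(trimethylsilyl)oxy]hept-1-en-3-yl]oxy}methyl)-2-(pyridin-2-yl)pyridinium trifluoromethanesulfonate (not isolated) | CC(C)(C)[Si](C)(C)O[C@@H](CC(OCc1ccc(OC)cc1)CO[Si](C)(C)C)[C@H](C=C)OC[n+]1ccccc1-c1ccccn1.[O-]S(=O)(=O)C(F)(F)F | intermediate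
12 | (4S,5S)-4-[(tert-butyldimethylsilyl)oxy]-2-[(4-methoxybenzyl)oxy]hept-6-ene-1,5-diol (C2 epimers) | CC(C)(C)[Si](C)(C)O[C@@H](CC(OCc1ccc(OC)cc1)CO)[C@H](C=C)O | intermediate
13 | (4S,5S)-4-[(tert-butyldimethylsilyl)oxy]-5-hydroxy-2-[(4-methoxybenzyl)oxy]hept-6-enal (not isolated) | CC(C)(C)[Si](C)(C)O[C@@H](CC(OCc1ccc(OC)cc1)C=O)[C@H](C=C)O | intermediate
14 | (5S,6S)-5-[(tert-butyldimethylsilyl)oxy]-6-ethenyl-3-[(4-methoxybenzyl)oxy]oxan-2-ol (not isolated) | CC(C)(C)[Si](C)(C)O[C@@H]1[C@H](C=C)OC(O)C(OCc2ccc(OC)cc2)C1 | intermediate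
15 | (5S,6S)-5-[(tert-butyldimethylsilyl)oxy]-6-ethenyl-3-[(4-methoxybenzyl)oxy]oxan-2-one (cis-5,6; C3 epimers) | CC(C)(C)[Si](C)(C)O[C@@H]1[C@H](C=C)OC(=O)C(OCc2ccc(OC)cc2)C1 | intermediate
16 | tert-butyl{[(2S,3S)-2-ethenyl-5-[(4-methoxybenzyl)oxy]-6-[(trimethylsilyl)oxy]-3,4-dihydro-2H-pyran-3-yl]oxy}dimethylsilane (not isolated) | CC(C)(C)[Si](C)(C)O[C@@H]1[C@H](C=C)OC(O[Si](C)(C)C)=C(OCc2ccc(OC)cc2)C1 | intermediate
17 | trimethylsilyl (1S,5S)-5-[(tert-butyldimethylsilyl)oxy]-1-[(4-methoxybenzyl)oxy]cyclohex-3-ene-1-carboxylate (not isolated) | CC(C)(C)[Si](C)(C)O[C@@H]1C=CC[C@@](OCc2ccc(OC)cc2)(C(=O)O[Si](C)(C)C)C1 | intermediate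
18 | (1S,5S)-5-[(tert-butyldimethylsilyl)oxy]-1-[(4-methoxybenzyl)oxy]cyclohex-3-ene-1-carboxylic acid | CC(C)(C)[Si](C)(C)O[C@@H]1C=CC[C@@](OCc2ccc(OC)cc2)(C(=O)O)C1 | intermediate
19 | [(1S,5S)-5-[(tert-butyldimethylsilyl)oxy]-1-[(4-methoxybenzyl)oxy]cyclohex-3-en-1-yl]methanol | CC(C)(C)[Si](C)(C)O[C@@H]1C=CC[C@@](OCc2ccc(OC)cc2)(CO)C1 | intermediate
20 | [(1S,5S)-5-[(tert-butyldimethylsilyl)oxy]-1-[(4-methoxybenzyl)oxy]cyclohex-3-en-1-yl]methyl methanesulfonate | CC(C)(C)[Si](C)(C)O[C@@H]1C=CC[C@@](OCc2ccc(OC)cc2)(COS(C)(=O)=O)C1 | intermediate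
21 | [(1S,5S)-5-[(tert-butyldimethylsilyl)oxy]-1-hydroxycyclohex-3-en-1-yl]methyl methanesulfonate (not isolated) | CC(C)(C)[Si](C)(C)O[C@@H]1C=CC[C@@](O)(COS(C)(=O)=O)C1 | intermediate
22 | (3S,7S)-7-[(tert-butyldimethylsilyl)oxy]-1-oxaspiro[2.5]oct-5-ene | CC(C)(C)[Si](C)(C)O[C@@H]1C=CC[C@@]2(CO2)C1 | intermediate
23 | 5-phenylpent-1-yne | C#CCCCc1ccccc1 | starting material
24 | 1,10-dibromodecane | BrCCCCCCCCCCBr | starting material
25 | lithium 5-phenylpent-1-yn-1-ide (not isolated) | [Li]C#CCCCc1ccccc1 | intermediate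
26 | (15-bromopentadec-4-yn-1-yl)benzene | BrCCCCCCCCCCC#CCCCc1ccccc1 | intermediate
27 | [(4Z)-15-bromopentadec-4-en-1-yl]benzene | BrCCCCCCCCCC/C=C\CCCc1ccccc1 | intermediate
28 | bromo[(11Z)-15-phenylpentadec-11-en-1-yl]magnesium (not isolated) | Br[Mg]CCCCCCCCCC/C=C\CCCc1ccccc1 | intermediate
29 | (1S,5S)-5-[(tert-butyldimethylsilyl)oxy]-1-[(12Z)-16-phenylhexadec-12-en-1-yl]cyclohex-3-en-1-ol | CC(C)(C)[Si](C)(C)O[C@@H]1C=CC[C@@](O)(CCCCCCCCCCC/C=C\CCCc2ccccc2)C1 | intermediate
30 | (1S,5S)-5-[(12Z)-16-phenylhexadec-12-en-1-yl]cyclohex-2-ene-1,5-diol | O[C@@H]1C=CC[C@@](O)(CCCCCCCCCCC/C=C\CCCc2ccccc2)C1 | target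

**Count**

Total steps: 15. Longest linear sequence: 13 (steps 1–11, 14, 15); the chain fragment takes 2 steps (12, 13).

**Steps most likely to fail**

1. Step 6. Under the silyl triflate the PMB ether may ionise as well, or the TBS group may migrate to the neighbouring hydroxyl once it is freed, so that removal of the MOM group alone is not clean. The fallback sets out from 10 and returns at 12. Both ether-type groups are cleaved on purpose with Me2BBr (CH2Cl2, −78 °C), which should spare the silyl ether, to give (4S,5S)-4-[(tert-butyldimethylsilyl)oxy]hept-6-ene-1,2,5-triol F1. The terminal 1,2-diol of this triol is re-acetalised with 4-methoxybenzaldehyde dimethyl acetal and pyridinium p-toluenesulfonate to (3S,4S)-4-[(tert-butyldimethylsilyl)oxy]-5-[2-(4-methoxyphenyl)-1,3-dioxolan-4-yl]pent-1-en-3-ol F2. Reductive opening with iBu2AlH as in step 5 then places the PMB group on the secondary oxygen and gives 12 directly.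

2. Step 5. Hydride delivery may follow the wrong regiochemistry if the aluminium is held by the MOM or silyl ether oxygens instead of the primary acetal oxygen, which would put the PMB group on the primary oxygen. The fallback sets out from 9 and returns at 10. The acetal is removed by transacetalisation (pyridinium p-toluenesulfonate, MeOH) to (4S,5S)-4-[(tert-butyldimethylsilyl)oxy]-5-(methoxymethoxy)hept-6-ene-1,2-diol F3. The primary hydroxyl is acylated selectively (pivaloyl chloride, pyridine, 0 °C) to (4S,5S)-4-[(tert-butyldimethylsilyl)oxy]-2-hydroxy-5-(methoxymethoxy)hept-6-en-1-yl 2,2-dimethylpropanoate F4. The secondary hydroxyl is benzylated with 4-methoxybenzyl 2,2,2-trichloroacetimidate and La(OTf)3 (cat.) to (4S,5S)-4-[(tert-butyldimethylsilyl)oxy]-2-[(4-methoxybenzyl)oxy]-5-(methoxymethoxy)hept-6-en-1-yl 2,2-dimethylpropanoate F5. Reductive removal of the pivalate with iBu2AlH (CH2Cl2, −78 °C) gives 10.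

3. Step 14. Magnesium halide present in the Grignard solution may open the 2,2-disubstituted epoxide to a bromohydrin or rearrange it to an aldehyde before the C–C bond forms, and Wurtz coupling may consume the bromide. The fallback sets out from 27 and 22 and returns at 29. Bromide 27 is converted with PhSO2Na (DMF, 60 °C) into [(4Z)-15-(phenylsulfonyl)pentadec-4-en-1-yl]benzene F6. Deprotonation with n-BuLi (THF, −78 °C) gives [(4Z)-15-lithio-15-(phenylsulfonyl)pentadec-4-en-1-yl]benzene F7, which opens 22 at its CH2 terminus in the presence of BF3·OEt2 to (1S,5S)-5-[(tert-butyldimethylsilyl)oxy]-1-[(12Z)-16-phenyl-2-(phenylsulfonyl)hexadec-12-en-1-yl]cyclohex-3-en-1-ol F8. Reductive desulfonylation with Na(Hg) and Na2HPO4 in MeOH gives 29.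

**Further compounds**

F1 | step 6 | (4S,5S)-4-[(tert-butyldimethylsilyl)oxy]hept-6-ene-1,2,5-triol | CC(C)(C)[Si](C)(C)O[C@@H](CC(O)CO)[C@H](C=C)O
F2 | step 6 | (3S,4S)-4-[(tert-butyldimethylsilyl)oxy]-5-[2-(4-methoxyphenyl)-1,3-dioxolan-4-yl]pent-1-en-3-ol | CC(C)(C)[Si](C)(C)O[C@@H](CC1COC(c2ccc(OC)cc2)O1)[C@H](C=C)O
F3 | step 5 | (4S,5S)-4-[(tert-butyldimethylsilyl)oxy]-5-(methoxymethoxy)hept-6-ene-1,2-diol | CC(C)(C)[Si](C)(C)O[C@@H](CC(O)CO)[C@H](C=C)OCOC
F4 | step 5 | (4S,5S)-4-[(tert-butyldimethylsilyl)oxy]-2-hydroxy-5-(methoxymethoxy)hept-6-en-1-yl 2,2-dimethylpropanoate | CC(C)(C)[Si](C)(C)O[C@@H](CC(O)COC(=O)C(C)(C)C)[C@H](C=C)OCOC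
F5 | step 5 | (4S,5S)-4-[(tert-butyldimethylsilyl)oxy]-2-[(4-methoxybenzyl)oxy]-5-(methoxymethoxy)hept-6-en-1-yl 2,2-dimethylpropanoate | CC(C)(C)[Si](C)(C)O[C@@H](CC(OCc1ccc(OC)cc1)COC(=O)C(C)(C)C)[C@H](C=C)OCOC
F6 | step 14 | [(4Z)-15-(phenylsulfonyl)pentadec-4-en-1-yl]benzene | O=S(=O)(CCCCCCCCCC/C=C\CCCc1ccccc1)c1ccccc1
F7 | step 14 | [(4Z)-15-lithio-15-(phenylsulfonyl)pentadec-4-en-1-yl]benzene | [Li]C(CCCCCCCCC/C=C\CCCc1ccccc1)S(=O)(=O)c1ccccc1
F8 | step 14 | (1S,5S)-5-[(tert-butyldimethylsilyl)oxy]-1-[(12Z)-16-phenyl-2-(phenylsulfonyl)hexadec-12-en-1-yl]cyclohex-3-en-1-ol | CC(C)(C)[Si](C)(C)O[C@@H]1C=CC[C@@](O)(CC(CCCCCCCCC/C=C\CCCc2ccccc2)S(=O)(=O)c2ccccc2)C1
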